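The question is how the share of links among links and capped ends moves when one charge is run four ways.

the same everywhere: first end groups 0.020 M; one-sided end groups 1.00 mM

|  | second end groups | time | remark |
|---|---|---|---|
| Sunday's | 0.0220 M (fed, over 4.00 h) | 5.0 h | a stirred flask in which second end groups is dosed at a steady rate over 4.00 h without added volume, worked up at 5.0 h |
| Thursday's | 0.0220 M |  | a single well-mixed tank run continuously and read at steady state, 25.0 h in it on average |
| Friday's | 0.0220 M | 5.0 h | a closed flask charged with all of it at once and left for 5.0 h |
| Saturday's | 0.0220 M |  | one stirred flow tank at steady state, fed with the mixture as stated, mean residence time 5.0 h |

1. the set-up with the highest share of links in all that became links or capped ends, at the outlet or at the end ("none" if the first two lie within 2 percentage points) (Sunday's / Thursday's / Friday's / Saturday's / none)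
2. share of links in all that became links or capped ends, at the outlet or at the end, Sunday's
3. share of links in all that became links or capped ends, at the outlet or at the end, Thursday's
4. share of links in all that became links or capped ends, at the outlet or at the end, Friday's
5. share of links in all that became links or capped ends, at the outlet or at the end, Saturday's

- in percentages every species weighs as the first end groups in it: one self-condensation product counts as two
- a step written with two of one species runs at k times the square of its concentration and takes two of it each time
- the stated concentrations are those of everything mixed, before any reaction; amounts are the same in each set-up
- the feed brings no volume worth counting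
- run time (Sunday's): 5.0 h

I reckon first, on Friday's flask. At the charged c(first end groups), a one-sided end group has a half-life of 0.636 min, far shorter than the 5.0 h run, so I book capped ends at the charged c(one-sided end groups). That gives the cap toll, the charged c(one-sided end groups) divided by the charged c(first end groups), 5.00%. With r the links as a fraction of first end groups charged, the share is r/(r + toll).

How large is r? A second end group forks: it links at a pseudo-first-order rate or decomposes. With c(first end groups) taken at half its charge, linking runs at 0.0177 min⁻¹ against 0.00599 min⁻¹, faster, so its chance of linking is 74.7%. Its half-life by decomposition, 1.9 h, is shorter than the run, so I send the whole charge through this fork. That gives r = 82.2% and a share of 94.3% for Friday's flask. My reckoning stops there.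

The forecast says 93.5% for Sunday's, 93% for Thursday's, 94% for Friday's and 92.6% for Saturday's, with best: none, on the ground that “the share depends only on how many links form”. My Friday figure of 94.3% differs from the forecast's 94% for Friday's flask by 0.30 percentage points.

The simulation gives 93.7%, 93.0%, 94.0% and 92.5% in that order, and best: none, since Friday's and Sunday's lie 0.30 points apart, inside the margin of 2 points.

    2 first end groups → self-condensation product (k1 = 0.00177 M⁻¹ min⁻¹)
    first end groups + one-sided end groups → capped ends (k2 = 54.5 M⁻¹ min⁻¹)
    first end groups + second end groups → links (k3 = 1.77 M⁻¹ min⁻¹)
    second end groups → decomposed reagent (k4 = 0.00599 min⁻¹)

The capping constant, 54.5 M⁻¹ min⁻¹, stands 30.8 times the linking constant, 1.77 M⁻¹ min⁻¹, and with capped ends held at the toll, Friday's 94.0% reads as links at 78.3% of the first end groups charged. Thursday's tank holds links at 66.0% of the first end groups charged, and against the same toll that makes a share of 93.0%.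

The numbers of this flask come from no measurement.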